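Numbering: C1 benzoyl bridgehead, C2 (OMe), C3, C4 (enone C=O), C5 prenyl bridgehead, C6 (CH2), C7 (CH with side chain), C8 (CMe2), C9 (bridging C=O); ring A = C1-C2-C3-C4-C5-C9, ring B = C1-C8-C7-C6-C5-C9. The plan rests on the C1–C8 bond of ring B, which joins the benzoyl-bearing bridgehead to the gem-dimethyl carbon (two neighbouring quaternary carbons).
Disconnection 1 (last skeletal bond, closes ring B): C1–C8, by capture of a C8 tertiary cation, generated from a tertiary alcohol, by the C9=C1 enol of a dearomatised, C3-brominated ring A.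
Disconnection 2: C5–C6, by alkylative dearomatisation of a prenylated bromo benzophenone (three steps from 5-methoxyresorcinol) with an enantiopure primary triflate; C7 comes from an oxazolidinone-controlled enolate acylation, C8 from MeMgBr, the E side chain from cross-metathesis.
After ring B: C3–Br to C3–prenyl by cross-coupling, then silyl ether to acetate.
Ring order: ring A is the original arene (dearomatised at C5); ring B is formed second and last.

Key step: step 14

Remark: the side-chain oxygen is carried as its TBDPS ether (steps 7 to 16) because an allylic acetate would be cleaved by LiBH4 and ionised by zerovalent palladium, and the tertiary hydroxyl as its TMS ether (steps 10 to 13); the C5 descriptor reads R in the 3-bromo compounds and S in the 3-prenyl compounds only because bromine changes the CIP ranking of C4 against C9, the geometry being the same.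

Step 1
Reactants: 1 5-methoxyresorcinol; 2 benzoyl chloride
Product: 3 (2,4-dihydroxy-6-methoxyphenyl)(phenyl)methanone
Conditions: AlCl3, PhNO2, 0 °C to rt; aq. HCl work-up
Reagents that add atoms: none
Why: Friedel–Crafts acylation at one of the two equivalent ring carbons flanked by OH and OMe (para to the other hydroxyl) should outweigh attack at the single carbon between the two hydroxyls, and the symmetric 2,6-dihydroxy-4-methoxy isomer is removed by chromatography.

Step 2
Reactants: 3 (2,4-dihydroxy-6-methoxyphenyl)(phenyl)methanone; 4 prenyl bromide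
Product: 5 [2,4-dihydroxy-6-methoxy-3-(3-methylbut-2-en-1-yl)phenyl](phenyl)methanone
Conditions: 10% aq. KOH, 0 °C to rt
Reagents that add atoms: none
Why: C-alkylation of the phenolate (aqueous-alkali C-prenylation) should occur mainly at the ring carbon between the two phenoxide oxygens, the most nucleophilic position, and the O-prenyl ether and the isomer prenylated next to the methoxy group are separated.

Step 3
Reactants: 5 [2,4-dihydroxy-6-methoxy-3-(3-methylbut-2-en-1-yl)phenyl](phenyl)methanone
Product: 6 [3-bromo-4,6-dihydroxy-2-methoxy-5-(3-methylbut-2-en-1-yl)phenyl](phenyl)methanone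
Conditions: NBS (1.0 equiv), CH2Cl2, −78 °C
Reagents that add atoms: N-bromosuccinimide, O=C1CCC(=O)N1Br
Why: electrophilic aromatic bromination at the only remaining ring C–H, which three oxygen substituents should make far more reactive than the prenyl double bond at low temperature; the bromine later blocks C3 and is the handle for prenylation.

Step 4
Reactants: 7 pent-4-enoyl chloride; 8 (S)-4-benzyloxazolidin-2-one
Product: 9 (S)-4-benzyl-3-(pent-4-enoyl)oxazolidin-2-one
Conditions: Et3N, DMAP (cat.), CH2Cl2, 0 °C to rt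
Reagents that add atoms: none
Why: DMAP-catalysed N-acylation attaches the oxazolidinone auxiliary to the acid chloride.

Step 5
Reactants: 9 (S)-4-benzyl-3-(pent-4-enoyl)oxazolidin-2-one; 10 methacrolein
Product: 11 (S)-4-benzyl-3-[(4E)-5-methyl-6-oxohex-4-enoyl]oxazolidin-2-one
Conditions: methacrolein (5 equiv), second-generation Hoveyda–Grubbs catalyst RuCl2(H2IMes)(=CH-C6H4-2-OiPr) (5 mol%), CH2Cl2, 40 °C
Reagents that add atoms: none
Why: olefin cross-metathesis of the terminal alkene with methacrolein should give the conjugated trisubstituted enal as the E isomer (chain trans to CHO) under thermodynamic control.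

Step 6
Reactants: 11 (S)-4-benzyl-3-[(4E)-5-methyl-6-oxohex-4-enoyl]oxazolidin-2-one
Product: 12 (S)-4-benzyl-3-[(4E)-6-hydroxy-5-methylhex-4-enoyl]oxazolidin-2-one
Conditions: NaBH4, CeCl3·7H2O, MeOH, −78 °C
Reagents that add atoms: none
Why: Luche 1,2-reduction converts the enal into the E allylic alcohol while the imide carbonyls stay untouched at this temperature.

Step 7
Reactants: 12 (S)-4-benzyl-3-[(4E)-6-hydroxy-5-methylhex-4-enoyl]oxazolidin-2-one
Product: 13 (S)-4-benzyl-3-[(4E)-6-(tert-butyldiphenylsilyloxy)-5-methylhex-4-enoyl]oxazolidin-2-one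
Conditions: TBDPSCl, imidazole, DMF, rt
Reagents that add atoms: tert-butyl(chloro)diphenylsilane, CC(C)(C)[Si](Cl)(c1ccccc1)c1ccccc1
Why: silyl ether formation at the primary allylic alcohol gives a group that should survive strong base, BF3 at low temperature and palladium catalysis.

Step 8
Reactants: 13 (S)-4-benzyl-3-[(4E)-6-(tert-butyldiphenylsilyloxy)-5-methylhex-4-enoyl]oxazolidin-2-one
Product: 14 (S)-4-benzyl-3-[(2R,4E)-2-acetyl-6-(tert-butyldiphenylsilyloxy)-5-methylhex-4-enoyl]oxazolidin-2-one
Conditions: LiN(iPr)2 (commercial solution), THF, −78 °C; AcCl, −78 °C; aq. NH4Cl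
Reagents that add atoms: acetyl chloride, CC(=O)Cl
Why: auxiliary-controlled C-acylation of the chelated lithium Z-enolate, in which acetyl chloride approaches the face opposite the benzyl group, sets the future C7 (R here); the β-keto imide should not epimerise because allylic strain keeps its C–H out of conjugation.

Step 9
Reactants: 14 (S)-4-benzyl-3-[(2R,4E)-2-acetyl-6-(tert-butyldiphenylsilyloxy)-5-methylhex-4-enoyl]oxazolidin-2-one
Product: 15 (S)-4-benzyl-3-[(2R,4E)-6-(tert-butyldiphenylsilyloxy)-2-(2-hydroxypropan-2-yl)-5-methylhex-4-enoyl]oxazolidin-2-one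
Conditions: MeMgBr (1.5 equiv), THF, −78 °C; aq. NH4Cl at −78 °C
Reagents that add atoms: methylmagnesium bromide, C[Mg]Br
Why: Grignard addition to the ketone, which is more electrophilic than the imide carbonyls and kinetically non-enolisable, gives the tertiary alcohol (future C8) without creating a new stereocentre.

Step 10
Reactants: 15 (S)-4-benzyl-3-[(2R,4E)-6-(tert-butyldiphenylsilyloxy)-2-(2-hydroxypropan-2-yl)-5-methylhex-4-enoyl]oxazolidin-2-one
Product: 16 (S)-4-benzyl-3-[(2R,4E)-6-(tert-butyldiphenylsilyloxy)-5-methyl-2-[2-(trimethylsilyloxy)propan-2-yl]hex-4-enoyl]oxazolidin-2-one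
Conditions: TMSOTf, 2,6-lutidine, CH2Cl2, −78 to 0 °C
Reagents that add atoms: trimethylsilyl trifluoromethanesulfonate, C[Si](C)(C)OS(=O)(=O)C(F)(F)F
Why: O-silylation of the tertiary alcohol with the silyl triflate masks it, so that no alkoxide can trigger retro-aldol cleavage in step 11 or oxetane formation from the later triflate.

Step 11
Reactants: 16 (S)-4-benzyl-3-[(2R,4E)-6-(tert-butyldiphenylsilyloxy)-5-methyl-2-[2-(trimethylsilyloxy)propan-2-yl]hex-4-enoyl]oxazolidin-2-one
Product: 17 (2S,4E)-6-(tert-butyldiphenylsilyloxy)-5-methyl-2-[2-(trimethylsilyloxy)propan-2-yl]hex-4-en-1-ol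
Conditions: LiBH4, H2O (1 equiv), Et2O, 0 °C
Reagents that add atoms: none
Why: reductive cleavage of the auxiliary by hydride attack at the exocyclic imide carbonyl gives the primary alcohol (future C6) without enolisation, so C7 is untouched (the label changes to S only through CIP ranking) and the auxiliary is recovered.

Step 12
Reactants: 17 (2S,4E)-6-(tert-butyldiphenylsilyloxy)-5-methyl-2-[2-(trimethylsilyloxy)propan-2-yl]hex-4-en-1-ol
Product: 18 (2S,4E)-6-(tert-butyldiphenylsilyloxy)-5-methyl-2-[2-(trimethylsilyloxy)propan-2-yl]hex-4-en-1-yl trifluoromethanesulfonate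
Conditions: Tf2O, 2,6-lutidine, CH2Cl2, −78 °C; cold aqueous work-up, used at once
Reagents that add atoms: trifluoromethanesulfonic anhydride, O=S(=O)(OS(=O)(=O)C(F)(F)F)C(F)(F)F
Why: sulfonate ester formation (triflation) turns the hindered, β-branched primary alcohol into an electrophile reactive enough for C-alkylation of a phenoxide.

Step 13
Reactants: 6 [3-bromo-4,6-dihydroxy-2-methoxy-5-(3-methylbut-2-en-1-yl)phenyl](phenyl)methanone; 18 (2S,4E)-6-(tert-butyldiphenylsilyloxy)-5-methyl-2-[2-(trimethylsilyloxy)propan-2-yl]hex-4-en-1-yl trifluoromethanesulfonate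
Product: 20 dearomatised dienone tertiary alcohol (6R in the ring; 2S in the chain), via O-trimethylsilyl dienone 19 (not isolated)
Conditions: LiN(SiMe3)2 (2.2 equiv, commercial solution), THF, −78 to 0 °C; then 1 M HCl, THF/MeOH, 0 °C to rt
Reagents that add atoms: none
Why: alkylative dearomatisation, in which the dilithium salt of 6 is C-alkylated by the primary triflate (SN2 at C6, C7 untouched) at the prenyl-bearing carbon between the two oxide oxygens, the site at which prenylated acylphloroglucinols are known to accept β-branched primary triflates, and the acid work-up hydrolyses the tertiary silyl ether; the remote C7 centre gives no useful facial bias at the new quaternary C5, so both C5 epimers are expected and 20 is separated by chromatography.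

Step 14
Reactants: 20 dearomatised dienone tertiary alcohol (6R in the ring; 2S in the chain)
Product: 21 3-bromo bicyclo[3.3.1]nonene dione (1R,5R,7S), silyl ether
Conditions: BF3·OEt2 (2 equiv), CH2Cl2, −78 to −20 °C; aq. NaHCO3
Reagents that add atoms: none
Why: BF3 binds the tertiary hydroxyl and ionises it to the C8 carbocation, which the C5 tether holds over the dienol of ring A; the enol carbon C1 (C9=C1, chelated to the benzoyl group) attacks it and loss of the enol proton leaves the non-enolisable C9 ketone. The closest known reaction type is the acid-mediated biomimetic cation–enol C-alkylation that turns dearomatised prenylated acylphloroglucinols into bicyclo[3.3.1]nonanes. Ring B (C1, C8, C7, C6, C5, C9) closes in a 6-(enolendo) mode, with the enol double bond inside the new ring and the cationic carbon bearing its two methyl groups outside it, through a boat-like arrangement that keeps the C7 chain pseudo-equatorial. The new stereocentre C1 is dictated by C5, because the three-atom tether from the quaternary C5 can reach C1 only on the face on which it stands, while C7 is carried through unchanged and ends syn to the C2–C4 bridge. The step needs C- over O-alkylation and attack by C1 instead of C3: enol-ether formation at O9 or O4 is reversible under the Lewis acid and should drain into the irreversible C–C bond, and C3 is blocked and deactivated by bromine. Low temperature and short contact time limit proton loss from the cation toward C7 and acid attack on the prenyl groups.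

Step 15
Reactants: 21 3-bromo bicyclo[3.3.1]nonene dione (1R,5R,7S), silyl ether; 22 prenylboronic acid pinacol ester
Product: 23 3-prenyl bicyclo[3.3.1]nonene dione (1R,5S,7S), silyl ether
Conditions: PdCl2(IPent)(3-chloropyridine) (5 mol%; IPent = 1,3-bis[2,6-di(pentan-3-yl)phenyl]imidazol-2-ylidene), K3PO4 (3 equiv), THF/H2O, 60 °C
Reagents that add atoms: none
Why: Suzuki–Miyaura coupling, in which zerovalent palladium inserts into the electron-poor C3–Br bond of the bromo vinylogous ester and the bulky carbene ligand should steer reductive elimination to the unsubstituted allyl terminus (prenyl, not 1,1-dimethylallyl), the silyl ether being inert where an allylic acetate would ionise.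

Step 16
Reactants: 23 3-prenyl bicyclo[3.3.1]nonene dione (1R,5S,7S), silyl ether
Product: 24 3-prenyl bicyclo[3.3.1]nonene dione (1R,5S,7S), allylic alcohol
Conditions: HF·pyridine, pyridine, THF, 0 °C to rt
Reagents that add atoms: none
Why: fluoride-mediated desilylation under buffered, non-basic conditions frees the allylic alcohol without retro-Claisen cleavage of the bridgehead 1,3-diketone or loss of the methyl enol ether.

Step 17
Reactants: 24 3-prenyl bicyclo[3.3.1]nonene dione (1R,5S,7S), allylic alcohol
Product: 25 target CNP0256662.1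
Conditions: Ac2O, pyridine, DMAP (cat.), CH2Cl2, 0 °C to rt
Reagents that add atoms: acetic anhydride, CC(=O)OC(C)=O
Why: DMAP-catalysed acetylation of the only hydroxyl group completes the target with all three stereocentres and the E alkene unchanged.

Compound list
1 | 5-methoxyresorcinol (5-methoxybenzene-1,3-diol) | COc1cc(O)cc(O)c1 | starting material
2 | benzoyl chloride | O=C(Cl)c1ccccc1 | starting material
3 | (2,4-dihydroxy-6-methoxyphenyl)(phenyl)methanone | COc1cc(O)cc(O)c1C(=O)c1ccccc1 | intermediate
4 | prenyl bromide (1-bromo-3-methylbut-2-ene) | CC(C)=CCBr | starting material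
5 | [2,4-dihydroxy-6-methoxy-3-(3-methylbut-2-en-1-yl)phenyl](phenyl)methanone | COc1cc(O)c(CC=C(C)C)c(O)c1C(=O)c1ccccc1 | intermediate
6 | [3-bromo-4,6-dihydroxy-2-methoxy-5-(3-methylbut-2-en-1-yl)phenyl](phenyl)methanone | COc1c(Br)c(O)c(CC=C(C)C)c(O)c1C(=O)c1ccccc1 | intermediate
7 | pent-4-enoyl chloride | C=CCCC(=O)Cl | starting material
8 | (S)-4-benzyloxazolidin-2-one | O=C1N[C@@H](Cc2ccccc2)CO1 | starting material
9 | (S)-4-benzyl-3-(pent-4-enoyl)oxazolidin-2-one | O=C1OC[C@H](Cc2ccccc2)N1C(=O)CCC=C | intermediate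
10 | methacrolein (2-methylprop-2-enal) | C=C(C)C=O | starting material
11 | (S)-4-benzyl-3-[(4E)-5-methyl-6-oxohex-4-enoyl]oxazolidin-2-one | O=C1OC[C@H](Cc2ccccc2)N1C(=O)CC/C=C(\C)C=O | intermediate
12 | (S)-4-benzyl-3-[(4E)-6-hydroxy-5-methylhex-4-enoyl]oxazolidin-2-one | O=C1OC[C@H](Cc2ccccc2)N1C(=O)CC/C=C(\C)CO | intermediate
13 | (S)-4-benzyl-3-[(4E)-6-(tert-butyldiphenylsilyloxy)-5-methylhex-4-enoyl]oxazolidin-2-one | O=C1OC[C@H](Cc2ccccc2)N1C(=O)CC/C=C(\C)CO[Si](c2ccccc2)(c2ccccc2)C(C)(C)C | intermediate
14 | (S)-4-benzyl-3-[(2R,4E)-2-acetyl-6-(tert-butyldiphenylsilyloxy)-5-methylhex-4-enoyl]oxazolidin-2-one | O=C1OC[C@H](Cc2ccccc2)N1C(=O)[C@H](C/C=C(\C)CO[Si](c2ccccc2)(c2ccccc2)C(C)(C)C)C(C)=O | intermediate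
15 | (S)-4-benzyl-3-[(2R,4E)-6-(tert-butyldiphenylsilyloxy)-2-(2-hydroxypropan-2-yl)-5-methylhex-4-enoyl]oxazolidin-2-one | O=C1OC[C@H](Cc2ccccc2)N1C(=O)[C@H](C/C=C(\C)CO[Si](c2ccccc2)(c2ccccc2)C(C)(C)C)C(C)(C)O | intermediate
16 | (S)-4-benzyl-3-[(2R,4E)-6-(tert-butyldiphenylsilyloxy)-5-methyl-2-[2-(trimethylsilyloxy)propan-2-yl]hex-4-enoyl]oxazolidin-2-one | O=C1OC[C@H](Cc2ccccc2)N1C(=O)[C@H](C/C=C(\C)CO[Si](c2ccccc2)(c2ccccc2)C(C)(C)C)C(C)(C)O[Si](C)(C)C | intermediate
17 | (2S,4E)-6-(tert-butyldiphenylsilyloxy)-5-methyl-2-[2-(trimethylsilyloxy)propan-2-yl]hex-4-en-1-ol | OC[C@H](C/C=C(\C)CO[Si](c1ccccc1)(c1ccccc1)C(C)(C)C)C(C)(C)O[Si](C)(C)C | intermediate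
18 | (2S,4E)-6-(tert-butyldiphenylsilyloxy)-5-methyl-2-[2-(trimethylsilyloxy)propan-2-yl]hex-4-en-1-yl trifluoromethanesulfonate | O=S(=O)(OC[C@H](C/C=C(\C)CO[Si](c1ccccc1)(c1ccccc1)C(C)(C)C)C(C)(C)O[Si](C)(C)C)C(F)(F)F | intermediate
19 | O-trimethylsilyl dienone: (6R)-4-benzoyl-2-bromo-6-{(2S,4E)-6-(tert-butyldiphenylsilyloxy)-5-methyl-2-[2-(trimethylsilyloxy)propan-2-yl]hex-4-en-1-yl}-5-hydroxy-3-methoxy-6-(3-methylbut-2-en-1-yl)cyclohexa-2,4-dien-1-one | COC1=C(Br)C(=O)[C@](CC=C(C)C)(C[C@H](C/C=C(\C)CO[Si](c2ccccc2)(c2ccccc2)C(C)(C)C)C(C)(C)O[Si](C)(C)C)C(O)=C1C(=O)c1ccccc1 | intermediate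
20 | dearomatised dienone tertiary alcohol: (6R)-4-benzoyl-2-bromo-6-[(2S,4E)-6-(tert-butyldiphenylsilyloxy)-2-(2-hydroxypropan-2-yl)-5-methylhex-4-en-1-yl]-5-hydroxy-3-methoxy-6-(3-methylbut-2-en-1-yl)cyclohexa-2,4-dien-1-one | COC1=C(Br)C(=O)[C@](CC=C(C)C)(C[C@H](C/C=C(\C)CO[Si](c2ccccc2)(c2ccccc2)C(C)(C)C)C(C)(C)O)C(O)=C1C(=O)c1ccccc1 | intermediate
21 | 3-bromo bicycle, silyl ether: (1R,5R,7S)-1-benzoyl-3-bromo-7-[(2E)-4-(tert-butyldiphenylsilyloxy)-3-methylbut-2-en-1-yl]-2-methoxy-8,8-dimethyl-5-(3-methylbut-2-en-1-yl)bicyclo[3.3.1]non-2-ene-4,9-dione (overview numbering) | COC1=C(Br)C(=O)[C@]2(CC=C(C)C)C[C@H](C/C=C(\C)CO[Si](c3ccccc3)(c3ccccc3)C(C)(C)C)C(C)(C)[C@@]1(C(=O)c1ccccc1)C2=O | intermediate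
22 | prenylboronic acid pinacol ester (4,4,5,5-tetramethyl-2-(3-methylbut-2-en-1-yl)-1,3,2-dioxaborolane) | CC(C)=CCB1OC(C)(C)C(C)(C)O1 | starting material
23 | 3-prenyl bicycle, silyl ether: (1R,5S,7S)-1-benzoyl-7-[(2E)-4-(tert-butyldiphenylsilyloxy)-3-methylbut-2-en-1-yl]-2-methoxy-8,8-dimethyl-3,5-bis(3-methylbut-2-en-1-yl)bicyclo[3.3.1]non-2-ene-4,9-dione (overview numbering) | COC1=C(CC=C(C)C)C(=O)[C@]2(CC=C(C)C)C[C@H](C/C=C(\C)CO[Si](c3ccccc3)(c3ccccc3)C(C)(C)C)C(C)(C)[C@@]1(C(=O)c1ccccc1)C2=O | intermediate
24 | 3-prenyl bicycle, allylic alcohol: (1R,5S,7S)-1-benzoyl-7-[(2E)-4-hydroxy-3-methylbut-2-en-1-yl]-2-methoxy-8,8-dimethyl-3,5-bis(3-methylbut-2-en-1-yl)bicyclo[3.3.1]non-2-ene-4,9-dione (overview numbering) | COC1=C(CC=C(C)C)C(=O)[C@]2(CC=C(C)C)C[C@H](C/C=C(\C)CO)C(C)(C)[C@@]1(C(=O)c1ccccc1)C2=O | intermediate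
25 | CNP0256662.1: (1R,5S,7S)-7-[(2E)-4-acetoxy-3-methylbut-2-en-1-yl]-1-benzoyl-2-methoxy-8,8-dimethyl-3,5-bis(3-methylbut-2-en-1-yl)bicyclo[3.3.1]non-2-ene-4,9-dione (overview numbering) | COC1=C(CC=C(C)C)C(=O)[C@]2(CC=C(C)C)C[C@H](C/C=C(\C)COC(C)=O)C(C)(C)[C@@]1(C(=O)c1ccccc1)C2=O | target

Total step count: 17. Longest linear sequence: 14 steps (steps 4 to 17, from pent-4-enoyl chloride and the auxiliary); the arene branch (steps 1 to 3) joins at step 13.

Steps most likely to fail

1. Step 14 (key step). The cation may be trapped by O9 or O4 as cyclic enol ethers that do not reopen. It may lose a proton toward C7 and be re-protonated, which erodes the C7 configuration, or undergo a hydride shift. The released protic acid may cyclise prenyl groups onto carbonyl oxygens, and difluoroboron chelation of the enol may lower its nucleophilicity. The fallback replaces Lewis-acid ionisation of an alcohol by light-driven proton transfer to an alkene. It sets out from 14: Takai–Lombardo methylenation (Zn, CH2Br2, TiCl4) of the ketone should give the isopropenyl imide F1 without touching the α-centre. LiBH4 then gives the isopropenyl alcohol F2, and Tf2O with 2,6-lutidine gives the isopropenyl triflate F3. Alkylative dearomatisation of 6 with it (LiN(SiMe3)2, THF) gives the isopropenyl dienone F4 after removal of the C5 epimer. Irradiation at about 370 nm in CH2Cl2 should let the excited chelated enol pass its proton to the terminal CH2 of the isopropenyl group (excited-state intramolecular proton transfer, a known way to close acyl-bridgehead bicyclo[3.3.1]nonanes of this class). The resulting C8 cation and enolate pair collapses at C1, and the route is rejoined at 21.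

2. Step 13. O-alkylation of the phenoxide oxygens may outrun C-alkylation at the already substituted C5. The absence of facial selectivity at C5 costs half of the material and demands a difficult separation of epimers. The hindered triflate may also decompose by elimination or oxetane formation. The fallback reverses the order in which the two C5 substituents are introduced and puts the C5 configuration under catalyst control. It sets out from 3 and 18: C-alkylation of the dilithium salt of 3 at the free ring carbon between the two hydroxyls should give the chain-bearing benzophenone F5, and NBS at −78 °C brominates the last ring C–H to give the chain-bearing bromo benzophenone F6. Dearomative prenylation with 4 then uses the more reactive allylic bromide under solid–liquid phase transfer (CsOH·H2O, N-(9-anthracenylmethyl)cinchonidinium or -cinchoninium bromide, toluene, −40 °C), where the chiral ammonium ion pair is meant to differentiate the two faces at C5 (the pseudoenantiomer of the salt is chosen so that this centre is formed as R). This comes back to the route at 19, which is hydrolysed to 20 as in step 13.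

3. Step 15. Bond formation may occur through the γ-carbon of the allyl unit and give the 1,1-dimethylallyl isomer. Oxidative addition at the hindered, tetrasubstituted C3–Br bond may be slow, and aqueous base may cleave the bridgehead benzoyl group by retro-Claisen reaction. The fallback is a base-free two-step prenylation from 21. Stille coupling with allyltributylstannane (Pd(PPh3)4, DMF, 80 °C) should give the 3-allyl bicycle F7, for which no α/γ question exists. Cross-metathesis with 2-methylbut-2-ene (second-generation Grubbs catalyst RuCl2(H2IMes)(PCy3)(=CHPh), short reaction time so that the trisubstituted, oxygenated side-chain alkene is not exchanged) then converts allyl into prenyl and comes back to the route at 23.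

Further compounds
F1 | step 14 | (S)-4-benzyl-3-[(2R,4E)-6-(tert-butyldiphenylsilyloxy)-5-methyl-2-(prop-1-en-2-yl)hex-4-enoyl]oxazolidin-2-one | O=C1OC[C@H](Cc2ccccc2)N1C(=O)[C@H](C/C=C(\C)CO[Si](c2ccccc2)(c2ccccc2)C(C)(C)C)C(C)=C
F2 | step 14 | (2R,4E)-6-(tert-butyldiphenylsilyloxy)-5-methyl-2-(prop-1-en-2-yl)hex-4-en-1-ol | OC[C@H](C/C=C(\C)CO[Si](c1ccccc1)(c1ccccc1)C(C)(C)C)C(C)=C
F3 | step 14 | (2R,4E)-6-(tert-butyldiphenylsilyloxy)-5-methyl-2-(prop-1-en-2-yl)hex-4-en-1-yl trifluoromethanesulfonate | O=S(=O)(OC[C@H](C/C=C(\C)CO[Si](c1ccccc1)(c1ccccc1)C(C)(C)C)C(C)=C)C(F)(F)F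
F4 | step 14 | (6R)-4-benzoyl-2-bromo-6-[(2S,4E)-6-(tert-butyldiphenylsilyloxy)-5-methyl-2-(prop-1-en-2-yl)hex-4-en-1-yl]-5-hydroxy-3-methoxy-6-(3-methylbut-2-en-1-yl)cyclohexa-2,4-dien-1-one | COC1=C(Br)C(=O)[C@](CC=C(C)C)(C[C@H](C/C=C(\C)CO[Si](c2ccccc2)(c2ccccc2)C(C)(C)C)C(C)=C)C(O)=C1C(=O)c1ccccc1
F5 | step 13 | [3-{(2S,4E)-6-(tert-butyldiphenylsilyloxy)-5-methyl-2-[2-(trimethylsilyloxy)propan-2-yl]hex-4-en-1-yl}-2,4-dihydroxy-6-methoxyphenyl](phenyl)methanone | COc1cc(O)c(C[C@H](C/C=C(\C)CO[Si](c2ccccc2)(c2ccccc2)C(C)(C)C)C(C)(C)O[Si](C)(C)C)c(O)c1C(=O)c1ccccc1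
F6 | step 13 | [3-bromo-5-{(2S,4E)-6-(tert-butyldiphenylsilyloxy)-5-methyl-2-[2-(trimethylsilyloxy)propan-2-yl]hex-4-en-1-yl}-4,6-dihydroxy-2-methoxyphenyl](phenyl)methanone | COc1c(Br)c(O)c(C[C@H](C/C=C(\C)CO[Si](c2ccccc2)(c2ccccc2)C(C)(C)C)C(C)(C)O[Si](C)(C)C)c(O)c1C(=O)c1ccccc1
F7 | step 15 | (1R,5S,7S)-3-allyl-1-benzoyl-7-[(2E)-4-(tert-butyldiphenylsilyloxy)-3-methylbut-2-en-1-yl]-2-methoxy-8,8-dimethyl-5-(3-methylbut-2-en-1-yl)bicyclo[3.3.1]non-2-ene-4,9-dione (overview numbering) | COC1=C(CC=C)C(=O)[C@]2(CC=C(C)C)C[C@H](C/C=C(\C)CO[Si](c3ccccc3)(c3ccccc3)C(C)(C)C)C(C)(C)[C@@]1(C(=O)c1ccccc1)C2=O
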